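**Retrosynthetic overview**
1. Target 10 ⇒ 9 ⇒ 8: late C–O bond formations on a cis-1,4-enediol (O-methylation at C6–OH, site-selective O-benzoylation at C3–OH).
2. 8 ⇒ diene 6: both allylic C–O bonds from an anti-facial singlet-oxygen [4+2] cycloaddition and O–O reduction.
3. 6 ⇒ o-quinol acetate 4: cis-selective 1,2-reduction, then a 1,2 O→O acetyl shift that moves the acetate from the C1 oxygen to the C2 oxygen.
4. 4 ⇒ phenol 3: the key C–O bond, made by a catalytic enantioselective ortho-acetoxylative dearomatisation that sets the quaternary carbinol centre; all other centres are relayed from it.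
5. 3 ⇒ salicyl alcohol + benzoic acid. No carbocycle is built: the six-membered ring is the arene ring of 1; the only ring formed is the transient endoperoxide 7 (step 4), opened in the same flask.

Locants used in the text: C1 = quaternary carbinol carbon (bears CH2OBz), C2 = CH–OAc, C3 = CH–OBz, C4=C5 = alkene, C6 = CH–OMe. The IUPAC names in the list number the ring the other way round.

Assumption: the target is taken exactly as the given SMILES, i.e. [(1R,2S,5R,6S)-6-acetoxy-5-benzoyloxy-1-hydroxy-2-methoxycyclohex-3-en-1-yl]methyl benzoate.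

Assumption: the sense of induction of the new catalyst in step 2 has no precedent. The (R,R)-antipode of 2-iodo-1,3-bis[1-(mesitylcarbamoyl)ethoxy]benzene is written; its mirror image is used if it delivers (R)-4.

**Step 1**
Reactants: 1 salicyl alcohol (2-hydroxybenzyl alcohol); 2 benzoic acid
Product: 3 2-hydroxybenzyl benzoate
Conditions: PPh3, DIAD, THF, 0 °C to rt
Reagents that add atoms: none
Why: Mitsunobu esterification: only the far more acidic benzoic acid (pKa 4 against 10 for the phenol) protonates the betaine, and benzoate displaces the primary benzylic oxyphosphonium (directly or through the o-quinone methide, same product), so the phenol stays free; no stereocentre.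

**Step 2**
Reactants: 3 2-hydroxybenzyl benzoate
Product: 4 [(1S)-1-acetoxy-6-oxocyclohexa-2,4-dien-1-yl]methyl benzoate
Conditions: (R,R)-lactamide iodoarene catalyst (10 mol %), AcOOH, AcOH, CH2Cl2, −20 °C
Reagents that add atoms: acetic acid CC(=O)O; peracetic acid CC(=O)OO (its reduced form, acetic acid, joins the same acetate pool)
Why: Proposed new method: a catalytic enantioselective Wessely-type ortho-acetoxylative dearomatisation, in which the chiral aryl-λ3-iodane diacetate formed in situ exchanges one acetate for the phenol, the benzoate C=O···I secondary bond turns the CH2OBz-bearing ortho carbon toward the catalyst, and an acetate held by a lactamide N–H is delivered to that carbon from the open face of the helical pocket with loss of ArI (associative SN2′-type ligand coupling; the non-ionising solvent suppresses free phenoxenium and hence para attack), forming the C1–O bond and the quaternary (S) centre; the closest known reaction types are the chiral-iodoarene-catalysed oxidative spirolactonisation of phenols (Kita-type, intramolecular carboxylate) and the racemic Wessely acetoxylation with Pb(OAc)4 or PhI(OAc)2.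

**Step 3**
Reactants: 4 [(1S)-1-acetoxy-6-oxocyclohexa-2,4-dien-1-yl]methyl benzoate
Product: 6 [(1S,6S)-6-acetoxy-1-hydroxycyclohexa-2,4-dien-1-yl]methyl benzoate, via cis-dienol 5 (not isolated)
Conditions: NaBH4, CeCl3·7H2O, MeOH–CH2Cl2, −78 °C; then Et3N (cat.), 0 °C
Reagents that add atoms: none
Why: Luche 1,2-reduction followed by a 1,2 O→O acyl shift: hydride should attack the carbonyl anti to the pseudoaxial, electron-withdrawing C1–OAc bond (polar Felkin–Anh), setting C2 (S) with OH cis to OAc; the cis hydroxyl then takes the acetyl from the tertiary oxygen through a five-membered orthoester (tertiary to secondary ester, downhill), which a trans epimer cannot do, so that epimer stays a separable secondary alcohol.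

**Step 4**
Reactants: 6 [(1S,6S)-6-acetoxy-1-hydroxycyclohexa-2,4-dien-1-yl]methyl benzoate
Product: 8 [(1R,2S,5R,6S)-6-acetoxy-1,2,5-trihydroxycyclohex-3-en-1-yl]methyl benzoate, via endoperoxide 7 (not isolated)
Conditions: O2, Rose Bengal (cat.), hν (white LED), CH2Cl2–MeOH, −30 °C; then thiourea, −30 °C to rt
Reagents that add atoms: dioxygen O=O
Why: Photooxygenation (singlet-oxygen [4+2] cycloaddition) is expected on the diene face anti to the two allylic C–O bonds (C1–OH, C2–OAc), with MeOH damping any hydroxyl-directed syn attack, and thiourea then reduces only the O–O bond, so C3–O and C6–O are set cis to each other and trans to the C1/C2 oxygens.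

**Step 5**
Reactants: 8 [(1R,2S,5R,6S)-6-acetoxy-1,2,5-trihydroxycyclohex-3-en-1-yl]methyl benzoate
Product: 9 [(1R,2S,5R,6S)-6-acetoxy-5-benzoyloxy-1,2-dihydroxycyclohex-3-en-1-yl]methyl benzoate
Conditions: BzCl (1.05 equiv), pyridine, CH2Cl2, −40 °C
Reagents that add atoms: benzoyl chloride O=C(Cl)c1ccccc1
Why: Kinetic site-selective O-acylation: the C3–OH flanked by CH(OAc) should react first, because the C6–OH is neopentylic and cis to the CH2OBz on the quaternary carbon and the tertiary OH is inert at −40 °C; no stereocentre is touched.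

**Step 6**
Reactants: 9 [(1R,2S,5R,6S)-6-acetoxy-5-benzoyloxy-1,2-dihydroxycyclohex-3-en-1-yl]methyl benzoate
Product: 10 [(1R,2S,5R,6S)-6-acetoxy-5-benzoyloxy-1-hydroxy-2-methoxycyclohex-3-en-1-yl]methyl benzoate
Conditions: Me3OBF4, Proton-sponge, 4 Å MS, CH2Cl2, 0 °C to rt
Reagents that add atoms: trimethyloxonium tetrafluoroborate C[O+](C)C.F[B-](F)(F)F
Why: Meerwein O-methylation with Proton-sponge as acid scavenger is non-basic, so no alkoxide forms and no acyl migration occurs; the only secondary OH is methylated, the tertiary OH is too hindered, and C6 keeps its configuration because only the O–H bond reacts.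

**Compound list**
1 | salicyl alcohol (2-hydroxybenzyl alcohol) | OCc1ccccc1O | starting material
2 | benzoic acid | OC(=O)c1ccccc1 | starting material
3 | 2-hydroxybenzyl benzoate | O=C(OCc1ccccc1O)c1ccccc1 | intermediate
4 | [(1S)-1-acetoxy-6-oxocyclohexa-2,4-dien-1-yl]methyl benzoate ((S)-o-quinol acetate) | O=C1C=CC=C[C@]1(OC(C)=O)COC(=O)c1ccccc1 | intermediate
5 | [(1S,6S)-1-acetoxy-6-hydroxycyclohexa-2,4-dien-1-yl]methyl benzoate (cis-dienol, OH cis to OAc) | O[C@H]1C=CC=C[C@]1(OC(C)=O)COC(=O)c1ccccc1 | intermediate
6 | [(1S,6S)-6-acetoxy-1-hydroxycyclohexa-2,4-dien-1-yl]methyl benzoate (tertiary OH cis to OAc) | CC(=O)O[C@H]1C=CC=C[C@]1(O)COC(=O)c1ccccc1 | intermediate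
7 | [(1S,4R,7S,8S)-8-acetoxy-7-hydroxy-2,3-dioxabicyclo[2.2.2]oct-5-en-7-yl]methyl benzoate (endoperoxide, O–O bridge anti to OH and OAc) | O2[C@H]1C=C[C@@H](O2)[C@H](OC(C)=O)[C@@]1(O)COC(=O)c1ccccc1 | intermediate
8 | [(1R,2S,5R,6S)-6-acetoxy-1,2,5-trihydroxycyclohex-3-en-1-yl]methyl benzoate | O[C@H]1C=C[C@@H](O)[C@H](OC(C)=O)[C@@]1(O)COC(=O)c1ccccc1 | intermediate
9 | [(1R,2S,5R,6S)-6-acetoxy-5-benzoyloxy-1,2-dihydroxycyclohex-3-en-1-yl]methyl benzoate | O[C@H]1C=C[C@@H](OC(=O)c2ccccc2)[C@H](OC(C)=O)[C@@]1(O)COC(=O)c1ccccc1 | intermediate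
10 | [(1R,2S,5R,6S)-6-acetoxy-5-benzoyloxy-1-hydroxy-2-methoxycyclohex-3-en-1-yl]methyl benzoate | CO[C@H]1C=C[C@@H](OC(=O)c2ccccc2)[C@H](OC(C)=O)[C@@]1(O)COC(=O)c1ccccc1 | target

**Total step count:** 6. **Longest linear sequence:** 6 (from 1).

**Steps most likely to fail**

Step 2 (the proposed new reaction). Neither the site selectivity (substituted ortho carbon against the free ortho and para positions) nor the enantioselectivity has precedent. The fallback uses known chemistry, sets out from 3 and comes back at 6. Phenol 3 is oxidised with Pb(OAc)4 in AcOH/CH2Cl2 (classical Wessely acetoxylation, ortho delivery from the aryloxy-lead(IV) acetate) to the racemic o-quinol acetate F1. The racemate is then reduced under catalyst control with (R)-Me-CBS and catecholborane at −78 °C, a divergent reaction on a racemic mixture. Taking the quaternary carbon as the large group, the oxazaborolidine delivers hydride to the same carbonyl face of both enantiomers. The (S)-enantiomer therefore gives cis-dienol 5, which shifts its acetyl on Et3N treatment to give 6. The (R)-enantiomer gives the trans-dienol F2, which cannot shift its acetate and is removed by chromatography. The ceiling is 50 % yield.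

Step 3. The facial selectivity of hydride addition next to a quaternary centre carrying OAc and CH2OBz is predicted, not proven. The fallback sets out from 4 and comes back at 5. The trans-dienol F3, which remains a secondary alcohol after the Et3N treatment and is therefore easy to separate from 6, is oxidised back to 4 with MnO2 in CH2Cl2. Dienone 4 is then reduced under catalyst control with (R)-Me-CBS/catecholborane instead of under substrate control, giving 5 and, after Et3N, 6.

Step 5. The C3/C6 selectivity of the benzoylation may be only moderate, and acyl migration could interfere. The fallback sets out from 8 and comes back at 10, with the ether formed before the ester. TBSCl/imidazole in DMF at 0 °C, which discriminates on sterics far more strongly than BzCl, gives the 3-O-TBS ether F4. Me3OBF4/Proton-sponge then gives the 6-O-methyl ether F5. HF·pyridine in THF frees the C3 alcohol F6, whose only secondary hydroxyl is benzoylated (BzCl, pyridine, DMAP) to give 10.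

**Further compounds**
F1 | step 2 | racemic [1-acetoxy-6-oxocyclohexa-2,4-dien-1-yl]methyl benzoate | CC(=O)OC1(COC(=O)c2ccccc2)C=CC=CC1=O
F2 | step 2 | [(1R,6S)-1-acetoxy-6-hydroxycyclohexa-2,4-dien-1-yl]methyl benzoate (trans-dienol) | O[C@H]1C=CC=C[C@@]1(OC(C)=O)COC(=O)c1ccccc1
F3 | step 3 | [(1S,6R)-1-acetoxy-6-hydroxycyclohexa-2,4-dien-1-yl]methyl benzoate (trans-dienol) | O[C@@H]1C=CC=C[C@]1(OC(C)=O)COC(=O)c1ccccc1
F4 | step 5 | [(1R,2S,5R,6S)-6-acetoxy-5-(tert-butyldimethylsilyloxy)-1,2-dihydroxycyclohex-3-en-1-yl]methyl benzoate | O[C@H]1C=C[C@@H](O[Si](C)(C)C(C)(C)C)[C@H](OC(C)=O)[C@@]1(O)COC(=O)c1ccccc1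
F5 | step 5 | [(1R,2S,5R,6S)-6-acetoxy-5-(tert-butyldimethylsilyloxy)-1-hydroxy-2-methoxycyclohex-3-en-1-yl]methyl benzoate | CO[C@H]1C=C[C@@H](O[Si](C)(C)C(C)(C)C)[C@H](OC(C)=O)[C@@]1(O)COC(=O)c1ccccc1
F6 | step 5 | [(1R,2S,5R,6S)-6-acetoxy-1,5-dihydroxy-2-methoxycyclohex-3-en-1-yl]methyl benzoate | CO[C@H]1C=C[C@@H](O)[C@H](OC(C)=O)[C@@]1(O)COC(=O)c1ccccc1
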